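**Strategy.** With the lactone carbonyl as C1, the butenolide stereocentre is C4 and the Z-trisubstituted alkene is C6=C7. The oxygen on C4 and the hydroxymethyl oxygen on C7 are the two ends of a pent-2-ene-1,5-diol. Joining them through one silicon atom therefore places C6=C7 in an eight-membered 1,3-dioxa-2-silacyclooct-5-ene, a ring that accepts only a cis alkene. The plan rests on the C6=C7 disconnection: ring-closing metathesis of a diisopropylsilylene-bridged diene unites both halves and fixes the Z geometry in one operation. The diene is assembled from an (R)-α-hydroxy ketone bearing the C6 vinyl group and a farnesol-derived 2-methylene alcohol. Butenolide annulation on the C3 ketone follows.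

Key step: step 14

Remark: the chain is numbered C1 (lactone carbonyl) onward and each CH2OH carbon is named by the carbon that carries it. The stannane used in step 11 is assumed not to be a catalogue compound and is made in step 10.

Step 1
Reactants: 1 (2E,6E)-farnesol
Product: 2 (2E,6E)-3,7,11-trimethyldodeca-2,6,10-trien-1-yl acetate
Conditions: Ac2O, Et3N, DMAP (cat.), CH2Cl2, 0 °C → rt
Reagents that add atoms: acetic anhydride, CC(=O)OC(C)=O
Why: DMAP-catalysed O-acylation masks the primary allylic alcohol and makes the neighbouring alkene the least electron-rich of the three before the allylic oxidation.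

Step 2
Reactants: 2 (2E,6E)-3,7,11-trimethyldodeca-2,6,10-trien-1-yl acetate
Product: 3 (2E,6E,10E)-12-hydroxy-3,7,11-trimethyldodeca-2,6,10-trien-1-yl acetate
Conditions: SeO2 (cat.), t-BuOOH, salicylic acid (cat.), CH2Cl2, 0 °C → rt, stopped at partial conversion
Reagents that add atoms: tert-butyl hydroperoxide, CC(C)(C)OO (stoichiometric oxygen source); selenium dioxide, O=[Se]=O (catalytic oxygen carrier)
Why: Riley allylic oxidation (ene reaction then [2,3]-sigmatropic shift) should attack the most electron-rich, least hindered terminal alkene at the methyl group trans to the chain, giving the E-configured primary allylic alcohol.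

Step 3
Reactants: 3 (2E,6E,10E)-12-hydroxy-3,7,11-trimethyldodeca-2,6,10-trien-1-yl acetate
Product: 4 (2E,6E,10E)-12-[(tert-butyldimethylsilyl)oxy]-3,7,11-trimethyldodeca-2,6,10-trien-1-yl acetate
Conditions: TBSCl, imidazole, CH2Cl2, 0 °C → rt
Reagents that add atoms: tert-butyldimethylsilyl chloride, CC(C)(C)[Si](C)(C)Cl
Why: Imidazole-promoted silyl ether formation differentiates the two chain termini with a group that later leaves together with the silicon bridge.

Step 4
Reactants: 4 (2E,6E,10E)-12-[(tert-butyldimethylsilyl)oxy]-3,7,11-trimethyldodeca-2,6,10-trien-1-yl acetate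
Product: 5 (2E,6E,10E)-12-[(tert-butyldimethylsilyl)oxy]-3,7,11-trimethyldodeca-2,6,10-trien-1-ol
Conditions: K2CO3 (cat.), MeOH, 0 °C → rt
Reagents that add atoms: none
Why: Base-catalysed transesterification with methanol removes the acetate, and a primary TBS ether is inert to carbonate in methanol.

Step 5
Reactants: 5 (2E,6E,10E)-12-[(tert-butyldimethylsilyl)oxy]-3,7,11-trimethyldodeca-2,6,10-trien-1-ol
Product: 7 [(2E,6E,10E)-12-bromo-2,6,10-trimethyldodeca-2,6,10-trien-1-yl]oxy(tert-butyl)dimethylsilane, via allylic methanesulfonate 6 (not isolated)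
Conditions: MsCl, Et3N, THF, −40 °C; then LiBr, THF, −40 → 0 °C
Reagents that add atoms: lithium bromide, [Li+].[Br-]; methanesulfonyl chloride, CS(=O)(=O)Cl (its atoms remain only in intermediate 6)
Why: Sulfonylation followed by Finkelstein-type SN2 displacement with bromide converts the primary allylic alcohol to the bromide without acid, so the silyl ether and the alkene geometry are preserved.

Step 6
Reactants: 7 [(2E,6E,10E)-12-bromo-2,6,10-trimethyldodeca-2,6,10-trien-1-yl]oxy(tert-butyl)dimethylsilane; 8 2-methylprop-2-en-1-ol (methallyl alcohol)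
Product: 10 (5E,9E,13E)-15-[(tert-butyldimethylsilyl)oxy]-6,10,14-trimethyl-2-methylidenepentadeca-5,9,13-trien-1-ol, via dilithiated methallyl alcohol 9 (not isolated)
Conditions: 8 (3 equiv), n-BuLi (1.95 equiv per 8), TMEDA, Et2O, 0 °C → rt; then 7, THF, −78 → 0 °C; H2O
Reagents that add atoms: n-butyllithium, [Li]CCCC (lithium of intermediate 9 only)
Why: Alkoxide-directed allylic lithiation gives a C,O-dianion whose carbanion alkylates the primary allylic bromide by SN2, installing C8, C7 with its exocyclic methylene and the C7 CH2OH in one step.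

Step 7
Reactants: 11 D-allylglycine [(R)-2-aminopent-4-enoic acid]
Product: 12 (R)-2-hydroxypent-4-enoic acid
Conditions: NaNO2, 1 M H2SO4 (aq), 0 °C → rt
Reagents that add atoms: water, O
Why: Diazotisation of the α-amino acid proceeds through an α-lactone (carboxylate displaces N2 with inversion, water opens with a second inversion), so the future C4 is obtained with net retention as R.

Step 8
Reactants: 12 (R)-2-hydroxypent-4-enoic acid
Product: 13 (R)-2-hydroxy-N-methoxy-N-methylpent-4-enamide
Conditions: MeNHOMe·HCl, EDC·HCl, HOBt, N-methylmorpholine, CH2Cl2, 0 °C → rt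
Reagents that add atoms: N,O-dimethylhydroxylamine hydrochloride, CNOC.Cl
Why: Carbodiimide/HOBt amide coupling should tolerate the free hindered α-hydroxyl, and an α-hydroxy acid has no azlactone pathway for racemisation.

Step 9
Reactants: 13 (R)-2-hydroxy-N-methoxy-N-methylpent-4-enamide
Product: 14 (R)-N-methoxy-N-methyl-2-[(triethylsilyl)oxy]pent-4-enamide
Conditions: TESCl, imidazole, CH2Cl2, 0 °C
Reagents that add atoms: chlorotriethylsilane, CC[Si](Cl)(CC)CC
Why: Imidazole-promoted silylation blocks the hydroxyl for the organolithium addition with a group that can later be removed without touching a PMB ether.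

Step 10
Reactants: 15 4-methoxybenzyl alcohol; 16 tributyl(iodomethyl)stannane
Product: 18 tributyl{[(4-methoxybenzyl)oxy]methyl}stannane, via sodium 4-methoxybenzyl oxide 17 (not isolated)
Conditions: NaH, THF–DMF, 0 °C; then 16, 0 °C → rt
Reagents that add atoms: sodium hydride, [Na+].[H-] (sodium of intermediate 17 only)
Why: Williamson ether synthesis, in which the alkoxide displaces iodide from the primary iodomethylstannane by SN2.

Step 11
Reactants: 18 tributyl{[(4-methoxybenzyl)oxy]methyl}stannane; 14 (R)-N-methoxy-N-methyl-2-[(triethylsilyl)oxy]pent-4-enamide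
Product: 20 (R)-1-[(4-methoxybenzyl)oxy]-3-[(triethylsilyl)oxy]hex-5-en-2-one, via (4-methoxybenzyloxy)methyllithium 19 (not isolated)
Conditions: 18, n-BuLi, THF, −78 °C; then 14, −78 °C; aq. NH4Cl
Reagents that add atoms: n-butyllithium, [Li]CCCC (lithium of intermediate 19 only)
Why: Tin–lithium exchange gives the α-alkoxymethyllithium, which adds once to the N-methoxy-N-methylamide (Weinreb ketone synthesis) because the chelated tetrahedral adduct persists until the quench, and C4 is not acidic in that adduct so its configuration is kept.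

Step 12
Reactants: 20 (R)-1-[(4-methoxybenzyl)oxy]-3-[(triethylsilyl)oxy]hex-5-en-2-one
Product: 21 (R)-3-hydroxy-1-[(4-methoxybenzyl)oxy]hex-5-en-2-one
Conditions: HF·pyridine, pyridine, THF, 0 °C
Reagents that add atoms: none
Why: Fluoride-driven desilylation of the labile TES ether under non-basic conditions frees the α-hydroxy ketone without enolising C4 or cleaving the PMB ether.

Step 13
Reactants: 21 (R)-3-hydroxy-1-[(4-methoxybenzyl)oxy]hex-5-en-2-one; 22 dichlorodiisopropylsilane; 10 (5E,9E,13E)-15-[(tert-butyldimethylsilyl)oxy]-6,10,14-trimethyl-2-methylidenepentadeca-5,9,13-trien-1-ol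
Product: 24 (R)-3-{[({(5E,9E,13E)-15-[(tert-butyldimethylsilyl)oxy]-6,10,14-trimethyl-2-methylidenepentadeca-5,9,13-trien-1-yl}oxy)diisopropylsilyl]oxy}-1-[(4-methoxybenzyl)oxy]hex-5-en-2-one, via chlorodiisopropylsilyl ether 23 (not isolated)
Conditions: 22 (1.1 equiv), imidazole, CH2Cl2, 0 °C, slow addition of 21; then 10, imidazole, DMAP (cat.), 0 °C → rt
Reagents that add atoms: none
Why: Stepwise nucleophilic substitution at silicon, in which the hindered secondary alcohol should displace only one chloride of the bulky dichlorosilane and the remaining Si–Cl is then taken by the unhindered primary allylic alcohol to give the mixed silaketal.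

Step 14
Reactants: 24 (R)-3-{[({(5E,9E,13E)-15-[(tert-butyldimethylsilyl)oxy]-6,10,14-trimethyl-2-methylidenepentadeca-5,9,13-trien-1-yl}oxy)diisopropylsilyl]oxy}-1-[(4-methoxybenzyl)oxy]hex-5-en-2-one
Product: 25 (R,Z)-1-{5-[(3E,7E,11E)-13-[(tert-butyldimethylsilyl)oxy]-4,8,12-trimethyltrideca-3,7,11-trien-1-yl]-2,2-diisopropyl-7,8-dihydro-4H-1,3,2-dioxasilocin-8-yl}-2-[(4-methoxybenzyl)oxy]ethan-1-one
Conditions: Grubbs II (10 mol %, two portions), 1,4-benzoquinone (20 mol %), toluene (2 mM), 80 °C, Ar sparge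
Reagents that add atoms: none
Why: Ring-closing olefin metathesis by the metallacyclobutane mechanism: the ruthenium alkylidene loads on the monosubstituted C6 vinyl group, adds [2+2] across the 1,1-disubstituted C7 methylene alkene and cycloreverts, releasing ethylene and forming C6=C7. The closest known reaction type is temporary silicon-tethered ring-closing metathesis, which delivers Z-trisubstituted alkenes inside seven- and eight-membered silaketals. The single ring formed, the eight-membered 1,3-dioxa-2-silacyclooct-5-ene, closes by this intramolecular metathesis of the two terminal alkenes, and because an E alkene would be prohibitively strained in a ring of this size, C5 and the C7 CH2O carbon end cis (Z). No stereocentre is created, and C4 is a spectator that is not enolised under the neutral conditions. The step needs site selectivity for the two terminal alkenes over the three trisubstituted chain alkenes and ring closure over dimerisation; the low reactivity of trisubstituted alkenes, the isopropyl groups on silicon, high dilution and ethylene removal should secure both, while benzoquinone suppresses migration of the terminal C6 alkene.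

Step 15
Reactants: 25 (R,Z)-1-{5-[(3E,7E,11E)-13-[(tert-butyldimethylsilyl)oxy]-4,8,12-trimethyltrideca-3,7,11-trien-1-yl]-2,2-diisopropyl-7,8-dihydro-4H-1,3,2-dioxasilocin-8-yl}-2-[(4-methoxybenzyl)oxy]ethan-1-one
Product: 26 (3R,5Z,9E,13E,17E)-3,19-dihydroxy-6-(hydroxymethyl)-1-[(4-methoxybenzyl)oxy]-10,14,18-trimethylnonadeca-5,9,13,17-tetraen-2-one
Conditions: HF·pyridine, pyridine, THF, 0 °C → rt
Reagents that add atoms: none
Why: Fluoride-mediated cleavage of all Si–O bonds removes the silicon bridge and the distal TBS ether in one operation, and the acidic rather than basic fluoride source should leave the liberated α-hydroxy ketone (C4) and the PMB ether untouched.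

Step 16
Reactants: 26 (3R,5Z,9E,13E,17E)-3,19-dihydroxy-6-(hydroxymethyl)-1-[(4-methoxybenzyl)oxy]-10,14,18-trimethylnonadeca-5,9,13,17-tetraen-2-one
Product: 27 (3R,5Z,9E,13E,17E)-19-[(tert-butyldimethylsilyl)oxy]-6-{[(tert-butyldimethylsilyl)oxy]methyl}-3-hydroxy-1-[(4-methoxybenzyl)oxy]-10,14,18-trimethylnonadeca-5,9,13,17-tetraen-2-one
Conditions: TBSCl (2.2 equiv), imidazole, CH2Cl2, −20 → 0 °C
Reagents that add atoms: tert-butyldimethylsilyl chloride, CC(C)(C)[Si](C)(C)Cl
Why: Chemoselective silylation, since the two unhindered primary allylic hydroxyls should react far faster than the secondary hydroxyl, which is hindered and deactivated by the adjacent carbonyl.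

Step 17
Reactants: 27 (3R,5Z,9E,13E,17E)-19-[(tert-butyldimethylsilyl)oxy]-6-{[(tert-butyldimethylsilyl)oxy]methyl}-3-hydroxy-1-[(4-methoxybenzyl)oxy]-10,14,18-trimethylnonadeca-5,9,13,17-tetraen-2-one; 28 (triphenylphosphoranylidene)ketene
Product: 30 (R)-5-[(2Z,6E,10E,14E)-16-[(tert-butyldimethylsilyl)oxy]-3-{[(tert-butyldimethylsilyl)oxy]methyl}-7,11,15-trimethylhexadeca-2,6,10,14-tetraen-1-yl]-4-{[(4-methoxybenzyl)oxy]methyl}furan-2(5H)-one, via phosphoranylidene acetate ester 29 (not isolated)
Conditions: 28, toluene, 90 °C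
Reagents that add atoms: none
Why: The C4 hydroxyl adds to the ketene ylide to give a stabilised ylide ester that closes the butenolide by intramolecular Wittig olefination with the C3 ketone, a sequence in which no bond to C4 is made or broken, so its R configuration is carried over.

Step 18
Reactants: 30 (R)-5-[(2Z,6E,10E,14E)-16-[(tert-butyldimethylsilyl)oxy]-3-{[(tert-butyldimethylsilyl)oxy]methyl}-7,11,15-trimethylhexadeca-2,6,10,14-tetraen-1-yl]-4-{[(4-methoxybenzyl)oxy]methyl}furan-2(5H)-one
Product: 31 (R)-5-[(2Z,6E,10E,14E)-16-[(tert-butyldimethylsilyl)oxy]-3-{[(tert-butyldimethylsilyl)oxy]methyl}-7,11,15-trimethylhexadeca-2,6,10,14-tetraen-1-yl]-4-(hydroxymethyl)furan-2(5H)-one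
Conditions: DDQ, CH2Cl2–pH 7 buffer, 0 °C
Reagents that add atoms: none
Why: Oxidative PMB ether cleavage by DDQ (oxidation to the benzylic oxocarbenium ion, then hydrolysis) should leave silyl ethers, isolated trisubstituted alkenes and the butenolide intact, and no free electron-rich allylic alcohol is present to be over-oxidised.

Step 19
Reactants: 31 (R)-5-[(2Z,6E,10E,14E)-16-[(tert-butyldimethylsilyl)oxy]-3-{[(tert-butyldimethylsilyl)oxy]methyl}-7,11,15-trimethylhexadeca-2,6,10,14-tetraen-1-yl]-4-(hydroxymethyl)furan-2(5H)-one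
Product: 32 Hippolide F [(R)-5-[(2Z,6E,10E,14E)-16-hydroxy-3-(hydroxymethyl)-7,11,15-trimethylhexadeca-2,6,10,14-tetraen-1-yl]-4-(hydroxymethyl)furan-2(5H)-one]
Conditions: HF·pyridine, pyridine, THF, 0 °C → rt
Reagents that add atoms: none
Why: Fluoride-driven desilylation of both primary TBS ethers under non-basic conditions should release the target without deprotonating the base-sensitive C4–H of the butenolide.

**Compound list**

1 | (2E,6E)-farnesol | CC(C)=CCC/C(C)=C/CC/C(C)=C/CO | starting material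
2 | (2E,6E)-3,7,11-trimethyldodeca-2,6,10-trien-1-yl acetate | CC(C)=CCC/C(C)=C/CC/C(C)=C/COC(C)=O | intermediate
3 | (2E,6E,10E)-12-hydroxy-3,7,11-trimethyldodeca-2,6,10-trien-1-yl acetate | C/C(=C\CC/C(C)=C/CC/C(C)=C/COC(C)=O)CO | intermediate
4 | (2E,6E,10E)-12-[(tert-butyldimethylsilyl)oxy]-3,7,11-trimethyldodeca-2,6,10-trien-1-yl acetate | C/C(=C\CC/C(C)=C/CC/C(C)=C/COC(C)=O)CO[Si](C)(C)C(C)(C)C | intermediate
5 | (2E,6E,10E)-12-[(tert-butyldimethylsilyl)oxy]-3,7,11-trimethyldodeca-2,6,10-trien-1-ol | C/C(=C\CC/C(C)=C/CC/C(C)=C/CO)CO[Si](C)(C)C(C)(C)C | intermediate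
6 | (2E,6E,10E)-12-[(tert-butyldimethylsilyl)oxy]-3,7,11-trimethyldodeca-2,6,10-trien-1-yl methanesulfonate (not isolated) | C/C(=C\CC/C(C)=C/CC/C(C)=C/COS(C)(=O)=O)CO[Si](C)(C)C(C)(C)C | intermediate
7 | [(2E,6E,10E)-12-bromo-2,6,10-trimethyldodeca-2,6,10-trien-1-yl]oxy(tert-butyl)dimethylsilane | C/C(=C\CC/C(C)=C/CC/C(C)=C/CBr)CO[Si](C)(C)C(C)(C)C | intermediate
8 | 2-methylprop-2-en-1-ol (methallyl alcohol) | C=C(C)CO | starting material
9 | dilithiated methallyl alcohol, lithium 2-(lithiomethyl)prop-2-en-1-olate (not isolated) | [Li]CC(=C)CO[Li] | intermediate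
10 | (5E,9E,13E)-15-[(tert-butyldimethylsilyl)oxy]-6,10,14-trimethyl-2-methylidenepentadeca-5,9,13-trien-1-ol | C/C(=C\CC/C(C)=C/CC/C(C)=C/CCC(=C)CO)CO[Si](C)(C)C(C)(C)C | intermediate
11 | D-allylglycine, (R)-2-aminopent-4-enoic acid | C=CC[C@@H](N)C(=O)O | starting material
12 | (R)-2-hydroxypent-4-enoic acid | C=CC[C@@H](O)C(=O)O | intermediate
13 | (R)-2-hydroxy-N-methoxy-N-methylpent-4-enamide | C=CC[C@@H](O)C(=O)N(C)OC | intermediate
14 | (R)-N-methoxy-N-methyl-2-[(triethylsilyl)oxy]pent-4-enamide | C=CC[C@@H](O[Si](CC)(CC)CC)C(=O)N(C)OC | intermediate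
15 | 4-methoxybenzyl alcohol | COc1ccc(CO)cc1 | starting material
16 | tributyl(iodomethyl)stannane | CCCC[Sn](CCCC)(CCCC)CI | starting material
17 | sodium 4-methoxybenzyl oxide (not isolated) | [Na+].[O-]Cc1ccc(OC)cc1 | intermediate
18 | tributyl{[(4-methoxybenzyl)oxy]methyl}stannane | CCCC[Sn](CCCC)(CCCC)COCc1ccc(OC)cc1 | intermediate
19 | (4-methoxybenzyloxy)methyllithium (not isolated) | [Li]COCc1ccc(OC)cc1 | intermediate
20 | (R)-1-[(4-methoxybenzyl)oxy]-3-[(triethylsilyl)oxy]hex-5-en-2-one | C=CC[C@@H](O[Si](CC)(CC)CC)C(=O)COCc1ccc(OC)cc1 | intermediate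
21 | (R)-3-hydroxy-1-[(4-methoxybenzyl)oxy]hex-5-en-2-one | C=CC[C@@H](O)C(=O)COCc1ccc(OC)cc1 | intermediate
22 | dichlorodiisopropylsilane | CC(C)[Si](Cl)(Cl)C(C)C | starting material
23 | (R)-3-{[chloro(diisopropyl)silyl]oxy}-1-[(4-methoxybenzyl)oxy]hex-5-en-2-one (not isolated) | C=CC[C@@H](O[Si](Cl)(C(C)C)C(C)C)C(=O)COCc1ccc(OC)cc1 | intermediate
24 | diisopropylsilylene-bridged diene: diisopropylsilyl bis-ether of the C4 hydroxyl of 21 and the hydroxyl of 10 (R at C4; chain alkenes E) | C/C(=C\CC/C(C)=C/CC/C(C)=C/CCC(=C)CO[Si](C(C)C)(C(C)C)O[C@H](CC=C)C(=O)COCc1ccc(OC)cc1)CO[Si](C)(C)C(C)(C)C | intermediate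
25 | eight-membered (Z)-silaketal: 2,2-diisopropyl-1,3-dioxa-2-silacyclooct-5-ene with the TBS-oxy trienyl chain on the ring alkene carbon C7 and the (R)-carbon C4 bearing the 2-(PMB-oxy)acetyl group | C/C(=C\CC/C(C)=C/CC/C(C)=C/CC/C1=C/C[C@H](C(=O)COCc2ccc(OC)cc2)O[Si](C(C)C)(C(C)C)OC1)CO[Si](C)(C)C(C)(C)C | intermediate
26 | (3R,5Z,9E,13E,17E)-3,19-dihydroxy-6-(hydroxymethyl)-1-[(4-methoxybenzyl)oxy]-10,14,18-trimethylnonadeca-5,9,13,17-tetraen-2-one | C/C(=C\CC/C(C)=C/CC/C(C)=C/CC/C(=C/C[C@@H](O)C(=O)COCc1ccc(OC)cc1)CO)CO | intermediate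
27 | (3R,5Z,9E,13E,17E)-19-[(tert-butyldimethylsilyl)oxy]-6-{[(tert-butyldimethylsilyl)oxy]methyl}-3-hydroxy-1-[(4-methoxybenzyl)oxy]-10,14,18-trimethylnonadeca-5,9,13,17-tetraen-2-one | C/C(=C\CC/C(C)=C/CC/C(C)=C/CC/C(=C/C[C@@H](O)C(=O)COCc1ccc(OC)cc1)CO[Si](C)(C)C(C)(C)C)CO[Si](C)(C)C(C)(C)C | intermediate
28 | (triphenylphosphoranylidene)ketene | O=C=C=P(c1ccccc1)(c1ccccc1)c1ccccc1 | starting material
29 | (triphenylphosphoranylidene)acetate ester of the C4 hydroxyl of 27 (not isolated) | C/C(=C\CC/C(C)=C/CC/C(C)=C/CC/C(=C/C[C@@H](OC(=O)C=P(c1ccccc1)(c1ccccc1)c1ccccc1)C(=O)COCc1ccc(OC)cc1)CO[Si](C)(C)C(C)(C)C)CO[Si](C)(C)C(C)(C)C | intermediate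
30 | (R)-5-[(2Z,6E,10E,14E)-16-[(tert-butyldimethylsilyl)oxy]-3-{[(tert-butyldimethylsilyl)oxy]methyl}-7,11,15-trimethylhexadeca-2,6,10,14-tetraen-1-yl]-4-{[(4-methoxybenzyl)oxy]methyl}furan-2(5H)-one | C/C(=C\CC/C(C)=C/CC/C(C)=C/CC/C(=C/C[C@H]1OC(=O)C=C1COCc2ccc(OC)cc2)CO[Si](C)(C)C(C)(C)C)CO[Si](C)(C)C(C)(C)C | intermediate
31 | (R)-5-[(2Z,6E,10E,14E)-16-[(tert-butyldimethylsilyl)oxy]-3-{[(tert-butyldimethylsilyl)oxy]methyl}-7,11,15-trimethylhexadeca-2,6,10,14-tetraen-1-yl]-4-(hydroxymethyl)furan-2(5H)-one | C/C(=C\CC/C(C)=C/CC/C(C)=C/CC/C(=C/C[C@H]1OC(=O)C=C1CO)CO[Si](C)(C)C(C)(C)C)CO[Si](C)(C)C(C)(C)C | intermediate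
32 | Hippolide F, (R)-5-[(2Z,6E,10E,14E)-16-hydroxy-3-(hydroxymethyl)-7,11,15-trimethylhexadeca-2,6,10,14-tetraen-1-yl]-4-(hydroxymethyl)furan-2(5H)-one | C/C(=C\CC/C(C)=C/CC/C(C)=C/CC/C(=C/C[C@H]1OC(=O)C=C1CO)CO)CO | target

**Total step count:** 19.
**Longest linear sequence:** 13 steps (steps 1–6 and 13–19, from farnesol).

**Steps most likely to fail**

1. Step 14. Closure of the eight-membered ring onto a 1,1-disubstituted alkene may be slow. Intermolecular metathesis through the C6 vinyl group, chelation of the ruthenium alkylidene by the C3 carbonyl, or migration of the terminal alkene could then take over. The fallback replaces the silicon bridge by an ester tether between the C7 CH2O oxygen and C3, giving a seven-membered ring, and builds the ketone afterwards. It sets out from 12 and 10 and comes back at 26.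
   - Mitsunobu esterification of 12 with 10 (PPh3, DIAD, THF, 0 °C) should acylate only the primary allylic alcohol and give (5E,9E,13E)-15-[(tert-butyldimethylsilyl)oxy]-6,10,14-trimethyl-2-methylidenepentadeca-5,9,13-trien-1-yl (R)-2-hydroxypent-4-enoate F1.
   - Ring-closing metathesis (Grubbs II, toluene, 80 °C, high dilution) should close the seven-membered lactone (R)-3-hydroxy-6-[(3E,7E,11E)-13-[(tert-butyldimethylsilyl)oxy]-4,8,12-trimethyltrideca-3,7,11-trien-1-yl]-4,7-dihydrooxepin-2(3H)-one F2, whose ring again forces C6=C7 to be cis.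
   - Aminolysis with MeNHOMe·HCl and i-PrMgCl (THF, −20 → 0 °C) should open the lactone to (2R,4Z,8E,12E,16E)-18-[(tert-butyldimethylsilyl)oxy]-2-hydroxy-5-(hydroxymethyl)-N-methoxy-N,9,13,17-tetramethyloctadeca-4,8,12,16-tetraenamide F3.
   - Silylation (TESCl, imidazole) should give the bis(triethylsilyl) ether of that amide F4.
   - Addition of 19 at −78 °C should give (3R,5Z,9E,13E,17E)-19-[(tert-butyldimethylsilyl)oxy]-1-[(4-methoxybenzyl)oxy]-10,14,18-trimethyl-3-[(triethylsilyl)oxy]-6-{[(triethylsilyl)oxy]methyl}nonadeca-5,9,13,17-tetraen-2-one F5.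
   - HF·pyridine should then remove all three silyl groups and deliver 26, from which steps 16–19 follow.

2. Step 17. Addition of the hindered C4 hydroxyl to the ketene ylide may be slow at the temperature needed, and enolisation of the α-acyloxy ketone could erode the configuration at C4 before the Wittig closure. The fallback separates acylation from olefination and runs the ring closure at low temperature. It sets out from 27 and comes back at 30.
   - Esterification of 27 with (diethoxyphosphoryl)acetic acid (EDC, DMAP cat., CH2Cl2, 0 °C) should give the C4 (diethoxyphosphoryl)acetate of 27 F6.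
   - An intramolecular Horner–Wadsworth–Emmons reaction under mild LiCl/i-Pr2NEt conditions (MeCN, 0 °C → rt) should then close the butenolide 30.

3. Step 13. Scrambling at silicon may occur: double substitution by one alcohol giving symmetrical bis-ethers, or hydrolysis of 23 before the second alcohol arrives. The fallback introduces the two Si–O bonds through different leaving groups. It sets out from 21 and comes back at 24.
   - Silylation of 21 with chlorodiisopropylsilane (imidazole, CH2Cl2, 0 °C) should give the isolable (R)-3-[(diisopropylsilyl)oxy]-1-[(4-methoxybenzyl)oxy]hex-5-en-2-one F7.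
   - NBS (CH2Cl2, 0 °C) should convert Si–H into Si–Br, giving (R)-3-{[bromo(diisopropyl)silyl]oxy}-1-[(4-methoxybenzyl)oxy]hex-5-en-2-one F8, which is not isolated.
   - Trapping with 10 and imidazole should give 24.

**Further compounds**

F1 | step 14 | (5E,9E,13E)-15-[(tert-butyldimethylsilyl)oxy]-6,10,14-trimethyl-2-methylidenepentadeca-5,9,13-trien-1-yl (R)-2-hydroxypent-4-enoate | C/C(=C\CC/C(C)=C/CC/C(C)=C/CCC(=C)COC(=O)[C@H](O)CC=C)CO[Si](C)(C)C(C)(C)C
F2 | step 14 | (R)-3-hydroxy-6-[(3E,7E,11E)-13-[(tert-butyldimethylsilyl)oxy]-4,8,12-trimethyltrideca-3,7,11-trien-1-yl]-4,7-dihydrooxepin-2(3H)-one | C/C(=C\CC/C(C)=C/CC/C(C)=C/CCC1=CC[C@@H](O)C(=O)OC1)CO[Si](C)(C)C(C)(C)C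
F3 | step 14 | (2R,4Z,8E,12E,16E)-18-[(tert-butyldimethylsilyl)oxy]-2-hydroxy-5-(hydroxymethyl)-N-methoxy-N,9,13,17-tetramethyloctadeca-4,8,12,16-tetraenamide | C/C(=C\CC/C(C)=C/CC/C(C)=C/CC/C(=C/C[C@@H](O)C(=O)N(C)OC)CO)CO[Si](C)(C)C(C)(C)C
F4 | step 14 | bis(triethylsilyl) ether of F3 (TES on the C4 oxygen and on the C7 CH2O oxygen) | C/C(=C\CC/C(C)=C/CC/C(C)=C/CC/C(=C/C[C@@H](O[Si](CC)(CC)CC)C(=O)N(C)OC)CO[Si](CC)(CC)CC)CO[Si](C)(C)C(C)(C)C
F5 | step 14 | (3R,5Z,9E,13E,17E)-19-[(tert-butyldimethylsilyl)oxy]-1-[(4-methoxybenzyl)oxy]-10,14,18-trimethyl-3-[(triethylsilyl)oxy]-6-{[(triethylsilyl)oxy]methyl}nonadeca-5,9,13,17-tetraen-2-one | C/C(=C\CC/C(C)=C/CC/C(C)=C/CC/C(=C/C[C@@H](O[Si](CC)(CC)CC)C(=O)COCc1ccc(OC)cc1)CO[Si](CC)(CC)CC)CO[Si](C)(C)C(C)(C)C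
F6 | step 17 | C4 (diethoxyphosphoryl)acetate of 27 | C/C(=C\CC/C(C)=C/CC/C(C)=C/CC/C(=C/C[C@@H](OC(=O)CP(=O)(OCC)OCC)C(=O)COCc1ccc(OC)cc1)CO[Si](C)(C)C(C)(C)C)CO[Si](C)(C)C(C)(C)C
F7 | step 13 | (R)-3-[(diisopropylsilyl)oxy]-1-[(4-methoxybenzyl)oxy]hex-5-en-2-one | C=CC[C@@H](O[SiH](C(C)C)C(C)C)C(=O)COCc1ccc(OC)cc1
F8 | step 13 | (R)-3-{[bromo(diisopropyl)silyl]oxy}-1-[(4-methoxybenzyl)oxy]hex-5-en-2-one | C=CC[C@@H](O[Si](Br)(C(C)C)C(C)C)C(=O)COCc1ccc(OC)cc1
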